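**Plan**

- Retrosynthesis: the dihydropyran ring C is opened at the O–C(spiro) and CH2–CH(Ph) bonds (retro oxa-[4+2]) to a benzylidene o-quinone methide and an exocyclic diene. The diene methylidene goes back to an enone carbonyl, ring A is cut at C8–C8a, and ring B is cut at C1–C2 and C4–C4a.
- Enabling feature: in ring B the alkene carbon C8a and the oxygen-bearing spiro carbon C2 are 1,3-related through C1. Ring B is therefore a masked 4-alkylcyclohexane-1,3-dione, the [3+3] sum of a methyl ketone (C1, C8a, C4a) and an acrylate (C2, C3, C4).
- Forward order: ring B (Michael–Claisen), ring A (cation–olefin closure onto the silylated dione), isopropenyl to isopropyl, C=O to C=CH2, then ring C with arene ring D in a three-component o-quinone methide cycloaddition.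
- Stereochemistry: the C5 methyl comes from (R)-citronellic acid. C4a and C8 are set together in the chair-like closure of ring A (C4a by dynamic resolution). The spiro carbon and the benzylic carbon are set in the cycloaddition (attack anti to the isopropyl group, exo arrangement).

Key step: step 2

Remark: the octalin carbons are numbered as in naphthalen-2-one (C2 carbonyl or spiro carbon, C1 vinyl CH, C8 isopropyl-bearing, C5 methyl-bearing, C4a ring-fusion CH); 1 of high enantiomeric purity and 12 are taken as purchased.

**Step 1**
Reactants: 1 (R)-citronellic acid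
Product: 2 (4R)-4,8-dimethylnon-7-en-2-one
Conditions: MeLi (2.2 equiv), Et2O, 0 °C → rt; then H2O
Reagents that add atoms: methyllithium, [Li]C
Why: The lithium carboxylate accepts one methyllithium and the adduct collapses to the methyl ketone only on work-up (ketone synthesis from a carboxylic acid and an organolithium), so no tertiary alcohol should form, and the β-stereocenter is not enolisable and is carried through unchanged.

**Step 2**
Reactants: 2 (4R)-4,8-dimethylnon-7-en-2-one; 3 methyl acrylate
Product: 5 4-[(2R)-6-methylhept-5-en-2-yl]cyclohexane-1,3-dione (both ring C4 epimers), via keto ester 4 (not isolated)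
Conditions: KOtBu (2.2 equiv), THF, 0 °C → rt, slow addition of 3; then 1 M HCl
Reagents that add atoms: none
Why: Under equilibrating alkoxide conditions the more substituted enolate of 2 adds to the β-carbon of 3 (Michael addition, the later C4–C4a bond), and the methyl-derived enolate of keto ester 4 then attacks the ester carbonyl (Claisen condensation, the later C1–C2 bond), the sequence being pulled forward by irreversible deprotonation of the 1,3-dione. This is the known Michael–Claisen [3+3] route from methyl ketones and acrylates to 4-substituted cyclohexane-1,3-diones. Ring B closes by 6-exo-trig attack of the enolate carbon on the ester carbonyl. The one new stereocenter, the ring carbon bearing the side chain (later C4a), is α to a carbonyl, forms as both epimers and is left unset on purpose, because it equilibrates and is resolved in step 3; the side-chain methyl stereocenter is untouched. The step needs Michael addition at the methylene and not the methyl group of 2, and a single addition of acrylate; the first rests on the thermodynamic preference for the more substituted enolate and on the fact that afterwards only the methyl group can reach the ester through a six-membered transition state. The second rests on slow addition of 3 and on the hindered donor carbon after the first addition.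

**Step 3**
Reactants: 5 4-[(2R)-6-methylhept-5-en-2-yl]cyclohexane-1,3-dione
Product: 8 (4aR,5R,8S)-5-methyl-8-(prop-1-en-2-yl)-4,4a,5,6,7,8-hexahydronaphthalen-2(3H)-one, via silyloxyenone 6 (not isolated), via bis-silyl ene adduct 7 (not isolated)
Conditions: Me3SiOTf (2.5 equiv), 2,6-di-tert-butyl-4-methylpyridine (2.5 equiv), CH2Cl2, −78 → 0 °C; then 1 M HCl, THF, 0 °C
Reagents that add atoms: none
Why: Proposed new method: Me3SiOTf silylates the enol of 5 to silyloxyenone 6 and then its carbonyl oxygen, which turns the silyloxy-bearing carbon (C8a) into an oxocarbenium-type electrophile (silyl transfer between the two oxygens is fast, so the site of the first silylation does not matter); the trisubstituted alkene attacks it through its less substituted carbon in a 6-exo cation–olefin closure of ring A, the tertiary cation loses a methyl proton to the hindered pyridine (ene-type termination) to give 7, and acid work-up eliminates the silyloxy group β to the carbonyl to give the enone. The closest known reactions are the Lewis-acid-mediated addition of π-nucleophiles to 3-silyloxy-2-en-1-ones and the carbonyl-ene cyclization of citronellal to isopulegol. Attack perpendicular to the planar cation forces the ring B bond at C4a to be axial on the forming chair, so with the methyl and the developing isopropenyl group equatorial, H-4a should end trans to the C5 methyl and cis to the C8 substituent as in the target, the mismatched C4a epimer being returned by reversible enolisation toward C4a (dynamic kinetic resolution).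

**Step 4**
Reactants: 8 (4aR,5R,8S)-5-methyl-8-(prop-1-en-2-yl)-4,4a,5,6,7,8-hexahydronaphthalen-2(3H)-one
Product: 9 (4aR,5R,8S)-5-methyl-8-(propan-2-yl)-4,4a,5,6,7,8-hexahydronaphthalen-2(3H)-one
Conditions: H2 (1 atm), RhCl(PPh3)3 (5 mol %), benzene, rt
Reagents that add atoms: none
Why: Homogeneous hydrogenation with RhCl(PPh3)3 should reduce the unhindered 1,1-disubstituted alkene and leave the trisubstituted conjugated alkene alone (chemoselective alkene hydrogenation, as in the reduction of carvone to carvotanacetone), under neutral conditions that do not touch the epimerisable C4a and C8 centers.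

**Step 5**
Reactants: 9 (4aR,5R,8S)-5-methyl-8-(propan-2-yl)-4,4a,5,6,7,8-hexahydronaphthalen-2(3H)-one
Product: 10 (1S,4R,4aR)-4-methyl-7-methylidene-1-(propan-2-yl)-1,2,3,4,4a,5,6,7-octahydronaphthalene
Conditions: Ph3PCH3Br, n-BuLi, THF, 0 °C; then 9, −78 → 0 °C
Reagents that add atoms: methyltriphenylphosphonium bromide, C[P+](c1ccccc1)(c1ccccc1)c1ccccc1.[Br-]
Why: Wittig methylenation of the unhindered enone carbonyl should give the conjugated exocyclic diene; the ylide is preformed and used cold without excess base so that the γ-hydrogens at C4a and C8 are not removed and the thermodynamically less favoured C4a configuration is kept.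

**Step 6**
Reactants: 10 (1S,4R,4aR)-4-methyl-7-methylidene-1-(propan-2-yl)-1,2,3,4,4a,5,6,7-octahydronaphthalene; 11 benzaldehyde; 12 2,4,6-trihydroxybenzene-1,3-dicarbaldehyde
Product: 14 Guajadial D, via o-quinone methide 13 (not isolated)
Conditions: NaOAc, AcOH, 80 °C
Reagents that add atoms: none
Why: Knoevenagel-type condensation of 12 at its free ring carbon with 11 gives o-quinone methide 13, which is trapped as an electron-poor oxadiene by the exocyclic 1,1-disubstituted alkene of 10 in an inverse-demand oxa-[4+2] cycloaddition (biomimetic three-component coupling); oxygen goes to the tertiary allylic carbon C2, approach anti to the pseudoaxial C8 isopropyl group should set the spiro center, and the (E)-benzylidene unit with the cyclohexenyl arm exo should set the benzylic center, its epimer being the expected by-product to be removed by chromatography.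

**Compound list**

1 | (R)-citronellic acid, (3R)-3,7-dimethyloct-6-enoic acid | C[C@H](CCC=C(C)C)CC(=O)O | starting material
2 | (4R)-4,8-dimethylnon-7-en-2-one | C[C@H](CCC=C(C)C)CC(C)=O | intermediate
3 | methyl acrylate | C=CC(=O)OC | starting material
4 | methyl (5R)-4-acetyl-5,9-dimethyldec-8-enoate (both C4 epimers; not isolated) | COC(=O)CCC(C(C)=O)[C@H](C)CCC=C(C)C | intermediate
5 | 4-[(2R)-6-methylhept-5-en-2-yl]cyclohexane-1,3-dione (both ring C4 epimers) | O=C1CC(=O)C(CC1)[C@H](C)CCC=C(C)C | intermediate
6 | 4-[(2R)-6-methylhept-5-en-2-yl]-3-(trimethylsilyloxy)cyclohex-2-en-1-one (not isolated) | C[Si](C)(C)OC1=CC(=O)CCC1[C@H](C)CCC=C(C)C | intermediate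
7 | trimethyl{[(4aR,5R,8S,8aS)-5-methyl-8-(prop-1-en-2-yl)-8a-(trimethylsilyloxy)-3,4,4a,5,6,7,8,8a-octahydronaphthalen-2-yl]oxy}silane (not isolated) | CC(=C)[C@@H]1CC[C@@H](C)[C@H]2CCC(O[Si](C)(C)C)=C[C@@]12O[Si](C)(C)C | intermediate
8 | (4aR,5R,8S)-5-methyl-8-(prop-1-en-2-yl)-4,4a,5,6,7,8-hexahydronaphthalen-2(3H)-one | CC(=C)[C@@H]1CC[C@@H](C)[C@H]2CCC(=O)C=C12 | intermediate
9 | (4aR,5R,8S)-5-methyl-8-(propan-2-yl)-4,4a,5,6,7,8-hexahydronaphthalen-2(3H)-one | CC(C)[C@@H]1CC[C@@H](C)[C@H]2CCC(=O)C=C12 | intermediate
10 | (1S,4R,4aR)-4-methyl-7-methylidene-1-(propan-2-yl)-1,2,3,4,4a,5,6,7-octahydronaphthalene | CC(C)[C@@H]1CC[C@@H](C)[C@H]2CCC(=C)C=C12 | intermediate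
11 | benzaldehyde | O=Cc1ccccc1 | starting material
12 | 2,4,6-trihydroxybenzene-1,3-dicarbaldehyde (diformylphloroglucinol) | O=Cc1c(O)cc(O)c(C=O)c1O | starting material
13 | (5E)-5-benzylidene-2,4-dihydroxy-6-oxocyclohexa-1,3-diene-1,3-dicarbaldehyde (o-quinone methide; not isolated) | O=C1/C(=C/c2ccccc2)C(O)=C(C=O)C(O)=C1C=O | intermediate
14 | Guajadial D (chroman centers 2S,4S; octalin centers 4aR,5R,8S) | CC(C)[C@@H]1CC[C@@H](C)[C@H]2CC[C@@]3(C=C12)C[C@@H](c1ccccc1)c1c(O)c(C=O)c(O)c(C=O)c1O3 | target

**Count**

Total steps: 6. Longest linear sequence: 6 steps (1 → 14).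

**Steps most likely to fail**

1. Step 3 (proposed new method). The silylated dione may condense with itself faster than the alkene closes onto it, the tertiary cation may lose the ring proton instead of a methyl proton (which would erase the C8 stereocenter), or the mismatched C4a epimer may fail to equilibrate. Fallback by known chemistry, setting out from 5 and returning at 8: enol etherification of 5 (MeOH, cat. TsOH) gives the vinylogous ester 3-methoxy-6-[(2R)-6-methylhept-5-en-2-yl]cyclohex-2-en-1-one F1. Reduction of its carbonyl with LiAlH4 and acid hydrolysis (Stork–Danheiser transposition) gives 4-[(2R)-6-methylhept-5-en-2-yl]cyclohex-2-en-1-one F2 as two C4 epimers. MeAlCl2 in CH2Cl2 at −78 °C closes ring A by the Lewis-acid-promoted conjugate ene cyclization of an alkenyl enone (the same perpendicular attack and chair, now on the enone β-carbon), and the matched epimer gives the cis-fused decalone (4aR,5R,8R,8aR)-5-methyl-8-(prop-1-en-2-yl)octahydronaphthalen-2(1H)-one F3. Thermodynamic silylation (Me3SiCl, NaI, Et3N), which for a cis-fused 2-decalone goes toward C1, gives trimethyl{[(4aR,5R,8R,8aR)-5-methyl-8-(prop-1-en-2-yl)-3,4,4a,5,6,7,8,8a-octahydronaphthalen-2-yl]oxy}silane F4, and Saegusa–Ito oxidation with Pd(OAc)2 in MeCN gives 8.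

2. Step 2. The Michael addition may occur at the methyl group instead of the hindered methylene (leading to the 2-alkyl dione), or the acrylate may add twice or oligomerise. Fallback, setting out from 2 and returning at 5: thermodynamic silylation (Me3SiCl, NaI, Et3N, MeCN) gives the more substituted enol ether trimethyl{[(2Z,4R)-4,8-dimethylnona-2,7-dien-2-yl]oxy}silane F5. Its Mukaiyama–Michael addition to 3 (cat. HNTf2, CH2Cl2, −78 °C, then aqueous work-up) gives 4 as an isolated, regiodefined keto ester, which is closed separately with KOtBu in THF to 5.

3. Step 6. Facial and exo/endo selectivity of the cycloaddition may be poor, and the acid-sensitive diene may isomerise at 80 °C in acetic acid before it is trapped. Fallback, setting out from 12 and 11 and returning at 14: condensation of 12, 11 and 4-methylbenzenesulfinic acid (HCO2H, H2O, rt) gives the isolable precursor 2,4,6-trihydroxy-5-[(4-methylbenzenesulfonyl)(phenyl)methyl]benzene-1,3-dicarbaldehyde F6. With 10 and NaHCO3 in CH2Cl2/H2O at 0 °C → rt it releases 13 by base-induced loss of sulfinate under non-acidic conditions and at low temperature, which should protect the diene and sharpen the selectivity, and 13 is trapped to 14.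

**Further compounds**

F1 | step 3 | 3-methoxy-6-[(2R)-6-methylhept-5-en-2-yl]cyclohex-2-en-1-one | COC1=CC(=O)C(CC1)[C@H](C)CCC=C(C)C
F2 | step 3 | 4-[(2R)-6-methylhept-5-en-2-yl]cyclohex-2-en-1-one | O=C1C=CC(CC1)[C@H](C)CCC=C(C)C
F3 | step 3 | (4aR,5R,8R,8aR)-5-methyl-8-(prop-1-en-2-yl)octahydronaphthalen-2(1H)-one | CC(=C)[C@@H]1CC[C@@H](C)[C@H]2CCC(=O)C[C@@H]12
F4 | step 3 | trimethyl{[(4aR,5R,8R,8aR)-5-methyl-8-(prop-1-en-2-yl)-3,4,4a,5,6,7,8,8a-octahydronaphthalen-2-yl]oxy}silane | CC(=C)[C@@H]1CC[C@@H](C)[C@H]2CCC(O[Si](C)(C)C)=C[C@@H]12
F5 | step 2 | trimethyl{[(2Z,4R)-4,8-dimethylnona-2,7-dien-2-yl]oxy}silane | C/C(O[Si](C)(C)C)=C/[C@H](C)CCC=C(C)C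
F6 | step 6 | 2,4,6-trihydroxy-5-[(4-methylbenzenesulfonyl)(phenyl)methyl]benzene-1,3-dicarbaldehyde | Cc1ccc(cc1)S(=O)(=O)C(c1ccccc1)c1c(O)c(C=O)c(O)c(C=O)c1O
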